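**Retrosynthetic overview**
- C4–OAc and the C1′–H bond: last-step Evans–Tishchenko reduction of a 4,5-dihydroxy-5-tridecanoylcyclopentenone with acetaldehyde (hydride delivered from O4, acetyl left on O4).
- Key bond, C5–O of the quaternary carbinol: capture of the C5 radical of the 2-acyl enone (a 1,3-diketone) by O2, anti to the C4 silyl ether.
- C5–C1′: aldol addition of the enolate of silyl-protected (4R)-4-hydroxycyclopent-2-en-1-one to tridecanal, then oxidation to the 1,3-diketone.
- Tridecanal: cross-metathesis of hept-6-enal with oct-1-ene, then hydrogenation.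
- Rings: the single cyclopentenone ring is bought intact with the C4 stereocentre; no ring is formed.

Assumption: hept-6-enal and (4R)-4-hydroxycyclopent-2-en-1-one are bought as such; ring atoms are called C1–C5 (C1 = ketone carbon) and the side-chain carbinol carbon C1′ throughout.

**Route**

Step 1
Reactants: 1 hept-6-enal; 2 oct-1-ene
Product: 4 tridecanal, via tridec-6-enal 3 (not isolated)
Conditions: 2 (4 equiv), second-generation Grubbs catalyst RuCl2(=CHPh)(PCy3)(H2IMes) (2 mol%), CH2Cl2, 40 °C; then 10% Pd/C, H2 (1 atm), EtOAc, rt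
Reagents that add atoms: none
Why: Cross-metathesis of two unhindered terminal alkenes, driven by loss of ethene and biased towards the cross product by the excess of 2, followed by hydrogenation of the isolated disubstituted alkene over Pd/C at 1 atm, which leaves the aldehyde intact; no stereocentre is formed.

Step 2
Reactants: 5 (4R)-4-hydroxycyclopent-2-en-1-one
Product: 6 (4R)-4-[(tert-butyldimethylsilyl)oxy]cyclopent-2-en-1-one
Conditions: TBSCl (1.2 equiv), imidazole (2 equiv), CH2Cl2, 0 °C to rt
Reagents that add atoms: tert-butyl(chloro)dimethylsilane (TBSCl), CC(C)(C)[Si](C)(C)Cl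
Why: Routine silylation of the secondary allylic alcohol, which leaves C4 untouched and turns the hydroxyl into a poor leaving group that tolerates the enolate chemistry of step 3.

Step 3
Reactants: 6 (4R)-4-[(tert-butyldimethylsilyl)oxy]cyclopent-2-en-1-one; 4 tridecanal
Product: 8 (4S,5R)-4-[(tert-butyldimethylsilyl)oxy]-5-(1-hydroxytridecyl)cyclopent-2-en-1-one (4,5-trans; both C1′ epimers), via lithium enolate 7 (not isolated)
Conditions: LiN(iPr)2 (1.1 equiv), THF, −78 °C, 20 min; then 4 (1.2 equiv), −78 °C, 30 min; AcOH (1.2 equiv) at −78 °C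
Reagents that add atoms: none
Why: Kinetic α′-deprotonation gives the cross-conjugated lithium dienolate 7, which undergoes aldol addition to the aldehyde at −78 °C faster than β-elimination of silanolate and anti to the C4 silyloxy group; the new centres at C5 and C1′ need no control because both are erased in steps 4 and 5.

Step 4
Reactants: 8 (4S,5R)-4-[(tert-butyldimethylsilyl)oxy]-5-(1-hydroxytridecyl)cyclopent-2-en-1-one
Product: 9 (4S)-4-[(tert-butyldimethylsilyl)oxy]-5-tridecanoylcyclopent-2-en-1-one
Conditions: Dess–Martin periodinane (1.3 equiv), CH2Cl2, 0 °C to rt, 1 h; cold Na2S2O3/NaHCO3 wash; used at once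
Reagents that add atoms: none
Why: Dess–Martin oxidation of the β-hydroxy ketone to the 1,3-diketone under non-basic conditions, which leaves the C4 silyl ether and stereocentre untouched and gives 9 mainly as its chelated exocyclic enol.

Step 5 (key step)
Reactants: 9 (4S)-4-[(tert-butyldimethylsilyl)oxy]-5-tridecanoylcyclopent-2-en-1-one
Product: 11 (4S,5S)-4-[(tert-butyldimethylsilyl)oxy]-5-hydroxy-5-tridecanoylcyclopent-2-en-1-one, via hydroperoxide 10 (not isolated)
Conditions: CeCl3·7H2O (10 mol%), O2 (1 atm), iPrOH, 0 °C to rt; then PPh3 (1.1 equiv), 0 °C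
Reagents that add atoms: dioxygen, O=O
Why: Cerium-catalysed aerobic α-hydroxylation of a 1,3-dicarbonyl compound: the trivalent cerium diketonate of 9 is oxidised by O2 to the tetravalent state, inner-sphere electron transfer releases the planar C5 radical, triplet O2 adds to it on the face opposite the bulky C4 silyloxy group (new C5–O bond trans to O4, 5S) and PPh3 reduces hydroperoxide 10, all without a free basic enolate that would expel the C4 oxygen.

Step 6
Reactants: 11 (4S,5S)-4-[(tert-butyldimethylsilyl)oxy]-5-hydroxy-5-tridecanoylcyclopent-2-en-1-one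
Product: 12 (4S,5S)-4,5-dihydroxy-5-tridecanoylcyclopent-2-en-1-one
Conditions: 48% aq. HF, MeCN, 0 °C to rt
Reagents that add atoms: none
Why: Acidic fluoride cleavage of the secondary silyl ether (desilylation), which avoids any alkoxide at O4 and therefore the retro-aldol opening of the β-hydroxy 1,3-diketone; no stereocentre is touched.

Step 7
Reactants: 12 (4S,5S)-4,5-dihydroxy-5-tridecanoylcyclopent-2-en-1-one
Product: 14 (4S,5R)-4-acetoxy-5-hydroxy-5-[(1S)-1-hydroxytridecyl]cyclopent-2-en-1-one (the target), via hemiacetal 13 (not isolated)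
Conditions: CH3CHO (10 equiv), SmI2 (30 mol%, pre-mixed with the aldehyde until the blue colour fades), THF, −10 °C
Reagents that add atoms: acetaldehyde, CC=O
Why: Evans–Tishchenko reduction: O4 forms a hemiacetal with acetaldehyde on trivalent samarium and passes its hydride to the C1′ ketone through a six-membered chair-like transition state (C3 equatorial, ketone oxygen axial and bridged by samarium to the hemiacetal oxygen and O5), which gives the 1,3-anti (1′S) carbinol, leaves the acetyl group regiospecifically on O4 and cannot reach the ring carbonyl.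

**Compound list**

1 | hept-6-enal | C=CCCCCC=O | starting material
2 | oct-1-ene | C=CCCCCCC | starting material
3 | tridec-6-enal (E/Z mixture, not isolated) | CCCCCCC=CCCCCC=O | intermediate
4 | tridecanal | CCCCCCCCCCCCC=O | intermediate
5 | (4R)-4-hydroxycyclopent-2-en-1-one | O=C1C=C[C@H](O)C1 | starting material
6 | (4R)-4-[(tert-butyldimethylsilyl)oxy]cyclopent-2-en-1-one | O=C1C=C[C@H](O[Si](C)(C)C(C)(C)C)C1 | intermediate
7 | lithium (3S)-3-[(tert-butyldimethylsilyl)oxy]cyclopenta-1,4-dien-1-olate (C5 enolate of 6, not isolated) | [Li+].[O-]C1=C[C@@H](O[Si](C)(C)C(C)(C)C)C=C1 | intermediate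
8 | (4S,5R)-4-[(tert-butyldimethylsilyl)oxy]-5-(1-hydroxytridecyl)cyclopent-2-en-1-one (4,5-trans; both C1′ epimers) | CCCCCCCCCCCCC(O)[C@H]1C(=O)C=C[C@@H]1O[Si](C)(C)C(C)(C)C | intermediate
9 | (4S)-4-[(tert-butyldimethylsilyl)oxy]-5-tridecanoylcyclopent-2-en-1-one (C5 epimerisable, mainly enol) | CCCCCCCCCCCCC(=O)C1C(=O)C=C[C@@H]1O[Si](C)(C)C(C)(C)C | intermediate
10 | (4S,5S)-4-[(tert-butyldimethylsilyl)oxy]-5-hydroperoxy-5-tridecanoylcyclopent-2-en-1-one (OOH trans to the silyl ether, not isolated) | CCCCCCCCCCCCC(=O)[C@]1(OO)C(=O)C=C[C@@H]1O[Si](C)(C)C(C)(C)C | intermediate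
11 | (4S,5S)-4-[(tert-butyldimethylsilyl)oxy]-5-hydroxy-5-tridecanoylcyclopent-2-en-1-one (OH trans to the silyl ether) | CCCCCCCCCCCCC(=O)[C@]1(O)C(=O)C=C[C@@H]1O[Si](C)(C)C(C)(C)C | intermediate
12 | (4S,5S)-4,5-dihydroxy-5-tridecanoylcyclopent-2-en-1-one (trans diol) | CCCCCCCCCCCCC(=O)[C@]1(O)C(=O)C=C[C@@H]1O | intermediate
13 | (4S,5S)-5-hydroxy-4-(1-hydroxyethoxy)-5-tridecanoylcyclopent-2-en-1-one (samarium-bound hemiacetal, hemiacetal carbon undefined, not isolated) | CCCCCCCCCCCCC(=O)[C@]1(O)C(=O)C=C[C@@H]1OC(C)O | intermediate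
14 | (4S,5R)-4-acetoxy-5-hydroxy-5-[(1S)-1-hydroxytridecyl]cyclopent-2-en-1-one (CNP0147374.3) | CCCCCCCCCCCC[C@H](O)[C@]1(O)C(=O)C=C[C@@H]1OC(C)=O | target

**Step count and risks**

Total steps: 7. Longest linear sequence: 6 (steps 2–7 from 5; the branch from 1 through steps 1 and 3–7 is also 6).

The three steps most likely to fail:

1. The radical hydroxylation (step 5). Diketone 9 can lose C4 integrity through a [1,5]-hydrogen shift in its cyclopentadienol tautomer during the slow aerobic reaction. Product 11 can also suffer retro-Claisen cleavage by iPrOH on the Lewis-acidic cerium, and facial selectivity may be incomplete. The fallback keeps the radical C–O bond formation but changes how the radical is made; it sets out from 9 and returns at 11. Bromination of 9 (N-bromosuccinimide, CH2Cl2, −40 °C, minutes) gives the non-enolisable tertiary bromide (4S,5S)-5-bromo-4-[(tert-butyldimethylsilyl)oxy]-5-tridecanoylcyclopent-2-en-1-one F1. Slow addition of Bu3SnH to F1 in toluene under dry air at 0 °C abstracts bromine, the same C5 radical is trapped by O2 anti to the silyl ether, and PPh3 work-up of hydroperoxide 10 gives 11.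

2. The Evans–Tishchenko reduction (step 7). The samarium alkoxide of 12 can open by retro-aldol cleavage of C4–C5, because the departing C5 carbanion is doubly stabilised. Hydride delivery through O5 or acetyl migration may also erode selectivity. The fallback sets out from 12 and returns at 14. Directed reduction with Me4N[BH(OAc)3] (MeCN/AcOH, −30 °C, acidic, hydride again delivered from O4 with 1,3-anti selectivity) gives the triol (4S,5R)-4,5-dihydroxy-5-[(1S)-1-hydroxytridecyl]cyclopent-2-en-1-one F2. The tertiary/secondary 1,2-diol is tied up with 2,2-dimethoxypropane/PPTS as the O5,O1′-acetonide F3. The remaining C4 hydroxyl is acetylated (Ac2O, pyridine, DMAP) to the acetonide acetate F4, and 80% aqueous AcOH at 40 °C releases 14.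

3. The aldol addition (step 3). Proton transfer from the enolisable aldehyde, retro-aldol on warming and loss of silanolate from 7 can all lower the yield of 8. The fallback sets out from 4 (partner: enolate 7 made from 6) and returns at 9. Oxidation of 4 with NaClO2/NaH2PO4/2-methylbut-2-ene (tBuOH/H2O) gives tridecanoic acid F5. Carbonyldiimidazole (CDI, THF) converts it into 1-(1H-imidazol-1-yl)tridecan-1-one F6. Irreversible C-acylation of 7 (2.2 equiv, THF, −78 °C) with F6 gives 9 directly, so the reversible aldol addition and step 4 are both bypassed.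

Further compounds
F1 | step 5 | (4S,5S)-5-bromo-4-[(tert-butyldimethylsilyl)oxy]-5-tridecanoylcyclopent-2-en-1-one (Br trans to the silyl ether) | CCCCCCCCCCCCC(=O)[C@]1(Br)C(=O)C=C[C@@H]1O[Si](C)(C)C(C)(C)C
F2 | step 7 | (4S,5R)-4,5-dihydroxy-5-[(1S)-1-hydroxytridecyl]cyclopent-2-en-1-one | CCCCCCCCCCCC[C@H](O)[C@]1(O)C(=O)C=C[C@@H]1O
F3 | step 7 | O5,O1′-isopropylidene acetal of F2 (spiro-dioxolane, C4 hydroxyl free, configuration as in F2) | CCCCCCCCCCCC[C@@H]1OC(C)(C)O[C@]12C(=O)C=C[C@@H]2O
F4 | step 7 | 4-O-acetate of F3 (O5,O1′-acetonide of the target) | CCCCCCCCCCCC[C@@H]1OC(C)(C)O[C@]12C(=O)C=C[C@@H]2OC(C)=O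
F5 | step 3 | tridecanoic acid | CCCCCCCCCCCCC(=O)O
F6 | step 3 | 1-(1H-imidazol-1-yl)tridecan-1-one | CCCCCCCCCCCCC(=O)n1ccnc1
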